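**Retrosynthetic overview**
- Target ⇒ phenethyl (E)-icos-2-enoate by hydrogenation of C2=C3 ⇒ phenethyl 3-hydroxyicosanoate by β-elimination through its mesylate.
- Key disconnection C2–C3: aldol addition of the lithium enolate of phenethyl acetate (C2 unit that already carries the finished ester) to octadecanal (C18 unit).
- Octadecanal ⇒ octadecan-1-ol by oxidation.
- No ring is formed anywhere; the only ring, the phenyl group, is bought as part of phenethyl acetate, and the ester C–O bond is never made or broken.

Assumption: the target has no stereocentre and no stereogenic double bond, so it is one achiral compound; the C3 carbinol centre of the aldol intermediates is carried as a racemate and is erased before the end.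

**Route**

Step 1
Reactants: 1 octadecan-1-ol
Product: 2 octadecanal
Conditions: TEMPO (10 mol %), PhI(OAc)2 (1.1 equiv), CH2Cl2, rt, 4 h; aq. Na2S2O3/NaHCO3 wash; used within a day
Reagents that add atoms: none
Why: The TEMPO/PhI(OAc)2 oxoammonium oxidation takes a primary alcohol to the aldehyde and stops there under anhydrous conditions, with no stereocentre involved.

Step 2
Reactants: 2 octadecanal; 3 phenethyl acetate
Product: 6 rac-phenethyl 3-hydroxyicosanoate, via lithium enolate of phenethyl acetate 4 (not isolated), via lithium aldolate 5 (not isolated)
Conditions: 3 (1.15 equiv), commercial LDA solution (1.1 equiv), THF, –78 °C, 30 min; 2 (1.0 equiv) in THF added slowly, –78 °C, 1 h; AcOH (1.5 equiv) in THF at –78 °C, then aqueous work-up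
Reagents that add atoms: none
Why: In this directed aldol addition the preformed kinetic lithium ester enolate adds to the unhindered aliphatic aldehyde at –78 °C faster than it self-condenses, the cold AcOH quench prevents retro-aldol, and the new C3 centre forms as a racemate that is erased in steps 4 and 5.

Step 3
Reactants: 6 rac-phenethyl 3-hydroxyicosanoate
Product: 7 rac-phenethyl 3-(methanesulfonyloxy)icosanoate
Conditions: MsCl (1.3 equiv), Et3N (1.5 equiv), CH2Cl2, 0 °C, 1 h; aqueous work-up, crude used directly
Reagents that add atoms: methanesulfonyl chloride, CS(=O)(=O)Cl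
Why: O-Sulfonylation of a secondary alcohol with MsCl/Et3N is fast and near-quantitative at 0 °C and leaves the ester untouched, with C3 still racemic.

Step 4
Reactants: 7 rac-phenethyl 3-(methanesulfonyloxy)icosanoate
Product: 8 phenethyl (E)-icos-2-enoate
Conditions: DBU (1.5 equiv), CH2Cl2, 0 °C to rt, 3 h; dilute HCl wash, silica plug
Reagents that add atoms: none
Why: E1cB β-elimination of the β-mesyloxy ester gives the conjugated, thermodynamically favoured E-enoate and destroys the C3 centre, and any Z or β,γ isomer is harmless because all converge in step 5.

Step 5
Reactants: 8 phenethyl (E)-icos-2-enoate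
Product: 9 phenethyl icosanoate
Conditions: H2 (1 atm), 10% Pd/C (5 mol %), EtOAc, rt, 6 h; filter through Celite, recrystallise from EtOH
Reagents that add atoms: none
Why: Heterogeneous catalytic hydrogenation saturates the conjugated C=C, while the ester, the arene and the homobenzylic (not benzylic) C–O bond are inert at 1 atm and rt, and the product has no stereocentre.

**Compound list**
1 | octadecan-1-ol (stearyl alcohol) | CCCCCCCCCCCCCCCCCCO | starting material
2 | octadecanal | CCCCCCCCCCCCCCCCCC=O | intermediate
3 | phenethyl acetate (2-phenylethyl acetate) | CC(=O)OCCc1ccccc1 | starting material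
4 | lithium enolate of phenethyl acetate (lithium 1-(2-phenylethoxy)ethenolate) | C=C(O[Li])OCCc1ccccc1 | intermediate
5 | lithium aldolate, lithium alkoxide of rac-phenethyl 3-hydroxyicosanoate | CCCCCCCCCCCCCCCCCC(O[Li])CC(=O)OCCc1ccccc1 | intermediate
6 | rac-phenethyl 3-hydroxyicosanoate | CCCCCCCCCCCCCCCCCC(O)CC(=O)OCCc1ccccc1 | intermediate
7 | rac-phenethyl 3-(methanesulfonyloxy)icosanoate | CCCCCCCCCCCCCCCCCC(OS(C)(=O)=O)CC(=O)OCCc1ccccc1 | intermediate
8 | phenethyl (E)-icos-2-enoate | CCCCCCCCCCCCCCCCC/C=C/C(=O)OCCc1ccccc1 | intermediate
9 | phenethyl icosanoate (achiral) | CCCCCCCCCCCCCCCCCCCC(=O)OCCc1ccccc1 | target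

**Summary**
Total step count: 5.
Longest linear sequence: 5 steps (1 → 2 → 6 → 7 → 8 → 9); 3 is used as bought.

**Three steps most likely to fail**

(i) Step 2, the aldol addition. The risks are that octadecanal crystallises out of THF at –78 °C, that the aldehyde is enolised, or that retro-aldol or ester self-condensation intervenes. The fallback is a Reformatsky reaction, which uses a non-basic zinc enolate at a temperature where the aldehyde is fully dissolved. It sets out from 2 and comes back to the route at 6. Commercial 2-phenylethanol is acylated with bromoacetyl bromide (pyridine, CH2Cl2, 0 °C) to give phenethyl bromoacetate F1. F1 and 2 are then added together to TMSCl-activated zinc dust in THF at gentle reflux. The bromozinc enolate F2 forms in the flask and adds to 2 to give the bromozinc aldolate F3, and a cold 1 M HCl quench gives 6.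

(ii) Step 1, the oxidation. The risks are incomplete conversion of the poorly soluble alcohol and loss of the waxy aldehyde 2 through oligomerisation or autoxidation on handling. The fallback avoids the aldehyde altogether and makes the same C2–C3 bond by a Claisen-type acylation at the acid oxidation level. It sets out from 3 and comes back at 6. Compound 3 is converted to its lithium enolate 4 (LDA, THF, –78 °C; 2.1 equiv, because the product consumes a second equivalent of enolate). The enolate is acylated with commercial stearoyl chloride (1.0 equiv, –78 °C, AcOH quench) to give phenethyl 3-oxoicosanoate F4. The ketone of F4 is reduced chemoselectively with NaBH4 (THF/i-PrOH, 0 °C) to give 6.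

(iii) Step 4, the elimination. The risks are a sluggish or untidy elimination and sulfur residues that later poison the palladium catalyst. The fallback removes the C3 oxygen by Barton–McCombie radical deoxygenation instead of elimination and hydrogenation. It sets out from 6 and comes back at 9, so steps 3 to 5 are skipped. Compound 6 is heated with 1,1'-thiocarbonyldiimidazole (cat. DMAP, 1,2-dichloroethane, 60 °C) to give phenethyl 3-[(imidazol-1-ylcarbonothioyl)oxy]icosanoate F5. Treating F5 with Bu3SnH and AIBN in toluene at reflux gives 9 directly.

**Further compounds**
F1 | step 2 | phenethyl bromoacetate | BrCC(=O)OCCc1ccccc1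
F2 | step 2 | bromozinc enolate (Reformatsky reagent) of phenethyl bromoacetate | Br[Zn]CC(=O)OCCc1ccccc1
F3 | step 2 | bromozinc aldolate of rac-phenethyl 3-hydroxyicosanoate | CCCCCCCCCCCCCCCCCC(O[Zn]Br)CC(=O)OCCc1ccccc1
F4 | step 1 | phenethyl 3-oxoicosanoate | CCCCCCCCCCCCCCCCCC(=O)CC(=O)OCCc1ccccc1
F5 | step 4 | rac-phenethyl 3-[(imidazol-1-ylcarbonothioyl)oxy]icosanoate | CCCCCCCCCCCCCCCCCC(OC(=S)n1ccnc1)CC(=O)OCCc1ccccc1
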